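The central benzene ring (C4b, C5, C6, C6a, C11a, C11b) of the indolo[2,3-a]carbazole is built from a five-membered cyclic sulfone. Its four adjacent carbons C4b(aryl), C5(OMe), C6(OMe) and C6a(aryl) are C2 to C5 of the precursor, 2,5-bis(4-chloro-2-nitrophenyl)-3,4-dimethoxythiophene 1,1-dioxide. Heating with norbornadiene forms C4b–C11b and C6a–C11a and expels SO2 and cyclopentadiene. This leaves C11a–H and C11b–H as the only free sites for a double nitrene closure of both pyrrole rings. To confine the risk to that step, sulfur is oxidised in an acyclic sulfide and the ring is then closed with diethyl oxalate, so no donor-rich thiophene must be oxidised.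

Key step: step 5

Assumption: 1-(bromomethyl)-4-chloro-2-nitrobenzene is taken to be a catalogue compound. The two transient cycloadducts of the key step are drawn as the isomers from exo attack on norbornadiene with the norbornene unit endo to the new ring alkene, a detail that aromatisation erases.

Step 1
Reactants: 1 1-(bromomethyl)-4-chloro-2-nitrobenzene (two equivalents)
Product: 3 bis(4-chloro-2-nitrobenzyl) sulfide, via sodium (4-chloro-2-nitrophenyl)methanethiolate 2 (not isolated)
Conditions: Na2S·9H2O (0.5 equiv, slow addition), THF/H2O, 0 °C to rt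
Reagents that add atoms: sodium sulfide, [Na+].[Na+].[S-2]
Why: This is a twofold SN2 thioether synthesis in which sulfide displaces the activated benzylic bromide and thiolate 2 is alkylated again at once, because keeping the halide in excess at low temperature leaves no room for Zinin-type attack on a nitro group.

Step 2
Reactants: 3 bis(4-chloro-2-nitrobenzyl) sulfide
Product: 5 bis(4-chloro-2-nitrobenzyl) sulfone, via sulfoxide 4 (not isolated)
Conditions: 30% aq. H2O2 (excess), AcOH, 70 °C
Reagents that add atoms: hydrogen peroxide, OO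
Why: This is a routine peroxide oxidation of a dialkyl sulfide to the sulfone, in which sulfur is an ordinary nucleophilic thioether and the nitro and aryl chloride groups are inert.

Step 3
Reactants: 5 bis(4-chloro-2-nitrobenzyl) sulfone; 6 diethyl oxalate
Product: 8 2,5-bis(4-chloro-2-nitrophenyl)-3,4-dihydroxythiophene 1,1-dioxide, via open-chain keto ester 7 (not isolated)
Conditions: NaOEt (2.5 equiv), EtOH/THF, N2, reflux; then 2 M HCl
Reagents that add atoms: none
Why: This Hinsberg-type double Claisen condensation is known for dibenzyl sulfones with oxalate esters and is related to the Reissert acylation of o-nitrotoluenes: each sulfonyl- and nitroaryl-stabilised benzylic carbanion acylates one ester group (the second as a 5-exo-trig Dieckmann closure), and formation of the twofold enediolate salt should pull the equilibria to the ring.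

Step 4
Reactants: 8 2,5-bis(4-chloro-2-nitrophenyl)-3,4-dihydroxythiophene 1,1-dioxide
Product: 10 2,5-bis(4-chloro-2-nitrophenyl)-3,4-dimethoxythiophene 1,1-dioxide, via monomethyl ether 9 (not isolated)
Conditions: Me2SO4 (3 equiv), K2CO3 (4 equiv), acetone, N2, reflux
Reagents that add atoms: dimethyl sulfate, COS(=O)(=O)OC
Why: This is a Williamson-type O-alkylation of an acidic enol with a hard methylating agent, as practised on Hinsberg 3,4-dihydroxythiophenes, and oxygen should win at both sites because the competing carbon is fully substituted and shielded by its ortho-nitroaryl group.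

Step 5
Reactants: 10 2,5-bis(4-chloro-2-nitrophenyl)-3,4-dimethoxythiophene 1,1-dioxide; 11 norbornadiene
Product: 14 1,4-bis(4-chloro-2-nitrophenyl)-2,3-dimethoxybenzene, via bridged sulfone 12 (not isolated), via fused cyclohexadiene 13 (not isolated)
Conditions: 11 (15 equiv), BHT (cat.), 1,2-dichlorobenzene, sealed vessel, 150 °C
Reagents that add atoms: none
Why: The cyclic sulfone of 10 is a locked s-cis diene without aromatic stabilisation, and its termini C2 and C5 should bond suprafacially to the exo face of one strained double bond of 11 in a thermal Diels–Alder reaction to give 12; cheletropic extrusion of SO2 then gives 13, and a retro-Diels–Alder reaction releases cyclopentadiene, both losses being pulled by the aromaticity gained in 14. The closest known reaction type is the use of norbornadiene as an acetylene equivalent toward halogenated or arylated thiophene 1,1-dioxides and tetraarylcyclopentadienones. The single new ring, the six-membered central carbocycle, is closed by an intermolecular [4+2] cycloaddition that makes C4b–C11b and C6a–C11a in the same event, so no Baldwin-type constraint applies. No stereocentre remains in 14, and those of 12 and 13 follow from exo attack on 11 and are deleted on aromatisation. Only one constitution is possible because each partner has a mirror plane bisecting its reacting π system, so the selectivity needed is cross-addition ahead of sulfone self-dimerisation and ahead of capture by liberated cyclopentadiene, which the aryl groups on both diene termini and the large excess of 11 should secure. The sulfonyl and nitroaryl groups lower the diene LUMO toward the high HOMO of the strained alkene, and the twisted aryl rings can turn both nitro groups to one face so that the other stays open.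

Step 6
Reactants: 14 1,4-bis(4-chloro-2-nitrophenyl)-2,3-dimethoxybenzene
Product: 16 borregomycin E (2,9-dichloro-5,6-dimethoxy-11,12-dihydroindolo[2,3-a]carbazole), via nitroaryl carbazole 15 (not isolated)
Conditions: PPh3 (6 equiv), 1,2-dichlorobenzene, N2, 180 °C
Reagents that add atoms: none
Why: In this twofold Cadogan reductive cyclisation PPh3 deoxygenates each nitro group to a nitrene-like species that closes onto the only adjacent C–H of the electron-rich central ring (one of C11a and C11b first, the other via 15), the other ortho positions being blocked by OMe, and PPh3 replaces a trialkyl phosphite so that N-alkylation is excluded.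

Compound list
1 | 1-(bromomethyl)-4-chloro-2-nitrobenzene | O=[N+]([O-])c1cc(Cl)ccc1CBr | starting material
2 | sodium (4-chloro-2-nitrophenyl)methanethiolate | [Na+].[S-]Cc1ccc(Cl)cc1[N+](=O)[O-] | intermediate
3 | bis(4-chloro-2-nitrobenzyl) sulfide | O=[N+]([O-])c1cc(Cl)ccc1CSCc1ccc(Cl)cc1[N+](=O)[O-] | intermediate
4 | bis(4-chloro-2-nitrobenzyl) sulfoxide | O=[N+]([O-])c1cc(Cl)ccc1CS(=O)Cc1ccc(Cl)cc1[N+](=O)[O-] | intermediate
5 | bis(4-chloro-2-nitrobenzyl) sulfone | O=[N+]([O-])c1cc(Cl)ccc1CS(=O)(=O)Cc1ccc(Cl)cc1[N+](=O)[O-] | intermediate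
6 | diethyl oxalate | CCOC(=O)C(=O)OCC | starting material
7 | ethyl 3-(4-chloro-2-nitrophenyl)-3-[(4-chloro-2-nitrobenzyl)sulfonyl]-2-oxopropanoate (racemic, present as its enolate) | CCOC(=O)C(=O)C(c1ccc(Cl)cc1[N+](=O)[O-])S(=O)(=O)Cc1ccc(Cl)cc1[N+](=O)[O-] | intermediate
8 | 2,5-bis(4-chloro-2-nitrophenyl)-3,4-dihydroxythiophene 1,1-dioxide | OC1=C(c2ccc(Cl)cc2[N+](=O)[O-])S(=O)(=O)C(c2ccc(Cl)cc2[N+](=O)[O-])=C1O | intermediate
9 | 2,5-bis(4-chloro-2-nitrophenyl)-3-hydroxy-4-methoxythiophene 1,1-dioxide | COC1=C(c2ccc(Cl)cc2[N+](=O)[O-])S(=O)(=O)C(c2ccc(Cl)cc2[N+](=O)[O-])=C1O | intermediate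
10 | 2,5-bis(4-chloro-2-nitrophenyl)-3,4-dimethoxythiophene 1,1-dioxide | COC1=C(c2ccc(Cl)cc2[N+](=O)[O-])S(=O)(=O)C(c2ccc(Cl)cc2[N+](=O)[O-])=C1OC | intermediate
11 | norbornadiene (bicyclo[2.2.1]hepta-2,5-diene) | C1=CC2C=CC1C2 | starting material
12 | 1,4-bis(4-chloro-2-nitrophenyl)-2,3-dimethoxy-1,4,4a,5,8,8a-hexahydro-1,4-epithio-5,8-methanonaphthalene S,S-dioxide (meso; fusion exo on the norbornene, endo on the thianorbornene) | COC1=C(OC)[C@]2(c5ccc(Cl)cc5[N+](=O)[O-])[C@@H]3[C@H]4C=C[C@H](C4)[C@@H]3[C@@]1(c5ccc(Cl)cc5[N+](=O)[O-])S2(=O)=O | intermediate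
13 | 5,8-bis(4-chloro-2-nitrophenyl)-6,7-dimethoxy-1,4,4a,8a-tetrahydro-1,4-methanonaphthalene (meso; cis fusion on the exo face) | COC1=C(c4ccc(Cl)cc4[N+](=O)[O-])[C@@H]2[C@H]3C=C[C@H](C3)[C@@H]2C(c4ccc(Cl)cc4[N+](=O)[O-])=C1OC | intermediate
14 | 1,4-bis(4-chloro-2-nitrophenyl)-2,3-dimethoxybenzene | COc1c(OC)c(-c2ccc(Cl)cc2[N+](=O)[O-])ccc1-c1ccc(Cl)cc1[N+](=O)[O-] | intermediate
15 | 7-chloro-2-(4-chloro-2-nitrophenyl)-3,4-dimethoxy-9H-carbazole | COc1c(OC)c2c3ccc(Cl)cc3[nH]c2cc1-c1ccc(Cl)cc1[N+](=O)[O-] | intermediate
16 | borregomycin E, 2,9-dichloro-5,6-dimethoxy-11,12-dihydroindolo[2,3-a]carbazole | COc1c(OC)c2c3ccc(Cl)cc3[nH]c2c2[nH]c3cc(Cl)ccc3c12 | target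

Total step count: 6. Longest linear sequence: 6 steps (1 to 16).

Steps most likely to fail

First, step 5. The cycloaddition may be too slow, because both diene termini are fully substituted and flanked by twisted ortho-nitroaryl rings. Oligomerisation of 11, or consumption of 10 by released cyclopentadiene, could then take over. The fallback sets out from 10 and comes back at 14, and it aromatises by elimination in place of cycloreversion. Compound 10 is heated in a sealed vessel at about 130 °C with n-butyl vinyl ether (C=COCCCC). This is a slimmer and more electron-rich two-carbon partner for an inverse-electron-demand Diels–Alder reaction. The bridged 5-butoxy-7-thiabicyclo[2.2.1]hept-2-ene 7,7-dioxide F1 should lose SO2 at once to give the 5-butoxycyclohexa-1,3-diene F2. This is isolated and treated with catalytic TsOH in refluxing toluene, so that loss of butan-1-ol gives 14.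

Second, step 3. The sequence may stall after the first acylation, because the doubly stabilised carbanion is a weak nucleophile. The ortho-nitrobenzylic anion may also decay by internal redox chemistry on long heating in base. The fallback sets out from 3 (together with 6) and comes back at 10, and it closes the ring before sulfur is oxidised.
- A Hinsberg thiophene synthesis of 3 with 6 (KOEt, EtOH/Et2O, the Reissert medium) uses the more nucleophilic sulfide-level carbanion. It should pass through the open-chain sulfanyl keto ester F3 and, driven by the aromaticity of the new ring, give 2,5-bis(4-chloro-2-nitrophenyl)thiophene-3,4-diol F4.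
- Me2SO4 and K2CO3 in acetone should lead via 2,5-bis(4-chloro-2-nitrophenyl)-4-methoxythiophen-3-ol F5 to 2,5-bis(4-chloro-2-nitrophenyl)-3,4-dimethoxythiophene F6.
- Excess mCPBA in warm 1,2-dichloroethane should oxidise sulfur via the thiophene 1-oxide F7 to 10.

The price is peracid oxidation of a donor-substituted thiophene, tempered here by two electron-poor aryl groups.

Third, step 6. Three things may go wrong:
- the second closure next to the first N–H may remain incomplete;
- a nitrene may attack a methoxy-bearing carbon;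
- nitrogen may be trapped by phosphorus as an iminophosphorane.

The fallback sets out from 14 and comes back at 16, and it generates the nitrenes from azides rather than by deoxygenation.
- Fe powder and NH4Cl in aqueous EtOH at 80 °C retain the aryl chlorides and should give 1,4-bis(2-amino-4-chlorophenyl)-2,3-dimethoxybenzene F8.
- NaNO2 in aqueous HCl at 0 °C gives the bis(diazonium) dichloride F9, which is treated in the same flask with NaN3 to give 1,4-bis(2-azido-4-chlorophenyl)-2,3-dimethoxybenzene F10.
- Catalysis by Rh2(O2CC7H15)4 in toluene at 60 °C, or thermolysis in 1,2-dichlorobenzene at 160 °C, should close one ring to give 2-(2-azido-4-chlorophenyl)-7-chloro-3,4-dimethoxy-9H-carbazole F11. The same conditions then close the other ring, which is the known carbazole synthesis from 2-azidobiaryls, to give 16.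

Further compounds
F1 | step 5 | 5-butoxy-1,4-bis(4-chloro-2-nitrophenyl)-2,3-dimethoxy-7-thiabicyclo[2.2.1]hept-2-ene 7,7-dioxide (racemic, endo/exo not defined) | CCCCOC1CC2(c3ccc(Cl)cc3[N+](=O)[O-])C(OC)=C(OC)C1(c4ccc(Cl)cc4[N+](=O)[O-])S2(=O)=O
F2 | step 5 | 5-butoxy-1,4-bis(4-chloro-2-nitrophenyl)-2,3-dimethoxycyclohexa-1,3-diene (racemic) | CCCCOC1CC(c2ccc(Cl)cc2[N+](=O)[O-])=C(OC)C(OC)=C1c1ccc(Cl)cc1[N+](=O)[O-]
F3 | step 3 | ethyl 3-(4-chloro-2-nitrophenyl)-3-[(4-chloro-2-nitrobenzyl)sulfanyl]-2-oxopropanoate (racemic) | CCOC(=O)C(=O)C(SCc1ccc(Cl)cc1[N+](=O)[O-])c1ccc(Cl)cc1[N+](=O)[O-]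
F4 | step 3 | 2,5-bis(4-chloro-2-nitrophenyl)thiophene-3,4-diol | Oc1c(-c2ccc(Cl)cc2[N+](=O)[O-])sc(-c2ccc(Cl)cc2[N+](=O)[O-])c1O
F5 | step 3 | 2,5-bis(4-chloro-2-nitrophenyl)-4-methoxythiophen-3-ol | COc1c(-c2ccc(Cl)cc2[N+](=O)[O-])sc(-c2ccc(Cl)cc2[N+](=O)[O-])c1O
F6 | step 3 | 2,5-bis(4-chloro-2-nitrophenyl)-3,4-dimethoxythiophene | COc1c(-c2ccc(Cl)cc2[N+](=O)[O-])sc(-c2ccc(Cl)cc2[N+](=O)[O-])c1OC
F7 | step 3 | 2,5-bis(4-chloro-2-nitrophenyl)-3,4-dimethoxythiophene 1-oxide | COC1=C(c2ccc(Cl)cc2[N+](=O)[O-])S(=O)C(c2ccc(Cl)cc2[N+](=O)[O-])=C1OC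
F8 | step 6 | 1,4-bis(2-amino-4-chlorophenyl)-2,3-dimethoxybenzene | COc1c(OC)c(-c2ccc(Cl)cc2N)ccc1-c1ccc(Cl)cc1N
F9 | step 6 | 2,2'-(2,3-dimethoxy-1,4-phenylene)bis(5-chlorobenzenediazonium) dichloride | COc1c(OC)c(-c2ccc(Cl)cc2[N+]#N)ccc1-c1ccc(Cl)cc1[N+]#N.[Cl-].[Cl-]
F10 | step 6 | 1,4-bis(2-azido-4-chlorophenyl)-2,3-dimethoxybenzene | COc1c(OC)c(-c2ccc(Cl)cc2N=[N+]=[N-])ccc1-c1ccc(Cl)cc1N=[N+]=[N-]
F11 | step 6 | 2-(2-azido-4-chlorophenyl)-7-chloro-3,4-dimethoxy-9H-carbazole | COc1c(OC)c2c3ccc(Cl)cc3[nH]c2cc1-c1ccc(Cl)cc1N=[N+]=[N-]
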